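**Strategy.** Ring atoms: C1 (bears the side chain), C2 (CH2), C3 (CHCl), C4 (C(OH)CH3), C5 (CHOH), C6 (CH–O-angelate). The cyclohexane is traced back to the carvone-type enone 8 (C5=O, C3=C4). Its ring arises by nickel-catalysed insertion of a propyne unit (C3, C4, CH3) into one C(O)–CH2 bond of the achiral 3-allylcyclobutanone 5, which forms C2–C3 and C4–C5 in one operation. The step exploits that C1, the only ring stereocentre of 8, lies on the mirror plane of 5: a chiral ligand that selects one of the two enantiotopic ring bonds sets C1, from which C3–C6 are relayed; the allyl group grows into the side chain.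

Key step: step 3

Remark: the sense of asymmetric induction in step 3 cannot be predicted (both ligand antipodes are commercial; the one giving (5S)-8 is meant), and the reagent antipodes in steps 6 and 13 are chosen by the accepted transition-state models.

Side-chain labels: C7 (sp2 carbon on C1, carries =CH2), C8 (CH–O-angelate), C9 (CH2), C10 and C11 (oxirane carbons). Angelate = (2Z)-2-methylbut-2-enoate.

Step 1
Reactants: 1 penta-1,4-diene; 2 trichloroacetyl chloride
Product: 4 racemic 2,2-dichloro-3-(prop-2-en-1-yl)cyclobutan-1-one, via dichloroketene 3 (not isolated)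
Conditions: Zn(Cu), POCl3, Et2O, reflux; 1 in fourfold excess
Reagents that add atoms: none
Why: Zinc dechlorination of 2 should generate dichloroketene, whose thermal [2+2] ketene–alkene cycloaddition with one alkene of excess 1 should join the carbonyl carbon to the terminal CH2 (usual regiochemistry); the new stereocentre is racemic and is erased in step 2.

Step 2
Reactants: 4 racemic 2,2-dichloro-3-(prop-2-en-1-yl)cyclobutan-1-one
Product: 5 3-(prop-2-en-1-yl)cyclobutan-1-one
Conditions: Zn dust, AcOH, 60 °C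
Reagents that add atoms: none
Why: Zinc/acetic acid reductive dehalogenation of the α,α-dichloro ketone should remove both chlorines without touching the alkene and give the achiral, mirror-symmetric cyclobutanone.

Step 3
Reactants: 5 3-(prop-2-en-1-yl)cyclobutan-1-one; 6 tributyl(prop-1-yn-1-yl)stannane
Product: 8 (5S)-2-methyl-5-(prop-2-en-1-yl)cyclohex-2-en-1-one, via stannyl enone 7 (not isolated)
Conditions: Ni(cod)2 (10 mol %), BINOL-derived N,N-bis(1-phenylethyl)phosphoramidite (20 mol %; diastereomer with the axis unlike both benzylic centres, antipode chosen for (5S)-8), toluene, 90 °C, 6 added slowly; then CF3CO2H, CH2Cl2, 0 °C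
Reagents that add atoms: none
Why: Proposed new method: zerovalent nickel should couple the C=O of 5 and the alkyne of 6 by oxidative cyclisation to a spiro oxanickelacyclopentene (C4–C5 bond), β-carbon elimination of one cyclobutane C(O)–CH2 bond should give a seven-membered nickelacycle, and C(sp2)–C(sp3) reductive elimination should form the C2–C3 bond, the new element being that the chiral phosphoramidite chooses between the two enantiotopic C(O)–CH2 bonds in an intermolecular alkyne insertion. The closest known reaction types are the Ni(cod)2/PCy3-catalysed intermolecular insertion of internal alkynes into 3-substituted cyclobutanones (racemic) and the enantioselective intramolecular alkene insertion into cyclobutanones under nickel–phosphoramidite catalysis. The six-membered ring is closed by ring expansion of the four-membered ring through reductive elimination from the nickelacycle (a formal [4+2] annulation), not by cyclisation of an open chain. The only new stereocentre, C1, is set by the ligand, because C1 lies on the mirror plane of 5 and the two ring bonds beside the carbonyl are enantiotopic. The step needs alkyne regioselectivity, which the tributylstannyl group should secure by sitting next to nickel so that the methyl-bearing carbon bonds to the carbonyl carbon, and chemoselectivity for the alkyne over the allyl alkene, which the stronger binding of alkynes to zerovalent nickel should secure. Acid then replaces tin by hydrogen at the same carbon (protodestannylation), leaving the C3=C4 alkene in place.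

Step 4
Reactants: 8 (5S)-2-methyl-5-(prop-2-en-1-yl)cyclohex-2-en-1-one
Product: 9 2-[(1R)-4-methyl-5-oxocyclohex-3-en-1-yl]acetaldehyde
Conditions: K2OsO4·2H2O (2 mol %), NaIO4 (4 equiv), 2,6-lutidine, 1,4-dioxane/H2O, rt
Reagents that add atoms: sodium periodate, [Na+].[O-]I(=O)(=O)=O (terminal oxidant; its oxygen reaches the aldehyde through the osmium catalyst)
Why: Lemieux–Johnson oxidative cleavage should cut the isolated monosubstituted alkene in preference to the electron-poor enone alkene; no stereocentre is formed or touched.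

Step 5
Reactants: 9 2-[(1R)-4-methyl-5-oxocyclohex-3-en-1-yl]acetaldehyde
Product: 10 2-[(1S)-4-methyl-5-oxocyclohex-3-en-1-yl]prop-2-enal
Conditions: 37 % aq. CH2O, pyrrolidine (10 mol %), propionic acid (10 mol %), i-PrOH, 45 °C
Reagents that add atoms: formaldehyde, C=O
Why: Amine-catalysed Mannich condensation and elimination (organocatalytic α-methylenation of an aldehyde) should install the C7=CH2 group at the only aldehyde α-carbon; no new stereocentre (the descriptor at C1 changes only by priority).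

Step 6
Reactants: 10 2-[(1S)-4-methyl-5-oxocyclohex-3-en-1-yl]prop-2-enal
Product: 11 (5S)-5-[(3R)-3-hydroxyhexa-1,5-dien-2-yl]-2-methylcyclohex-2-en-1-one
Conditions: (+)-Ipc2B(allyl) (from (−)-α-pinene), Et2O, −78 °C; then 2-aminoethanol, rt
Reagents that add atoms: (+)-B-allyldiisopinocampheylborane, C=CCB(C1CC2CC(C1C)C2(C)C)C1CC2CC(C1C)C2(C)C
Why: Brown asymmetric allylboration through a chair-like six-membered transition state should add allyl to the aldehyde only (the ring ketone is far less reactive at −78 °C) and set C8 under reagent control as the 8R alcohol.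

Step 7
Reactants: 11 (5S)-5-[(3R)-3-hydroxyhexa-1,5-dien-2-yl]-2-methylcyclohex-2-en-1-one; 12 2-methylbut-2-ene
Product: 13 (5S)-5-[(3R)-3-hydroxy-6-methylhepta-1,5-dien-2-yl]-2-methylcyclohex-2-en-1-one
Conditions: 12 as co-solvent, second-generation Hoveyda–Grubbs catalyst RuCl2(H2IMes)(=CH-C6H4-2-O-i-Pr) (5 mol %), CH2Cl2, 40 °C
Reagents that add atoms: none
Why: Olefin cross-metathesis of the monosubstituted alkene with excess 12 should turn allyl into prenyl, the 1,1-disubstituted and ring alkenes being too hindered to react; no stereocentre is touched.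

Step 8
Reactants: 13 (5S)-5-[(3R)-3-hydroxy-6-methylhepta-1,5-dien-2-yl]-2-methylcyclohex-2-en-1-one
Product: 14 (5R,6R)-6-hydroxy-5-[(3R)-3-hydroxy-6-methylhepta-1,5-dien-2-yl]-2-methylcyclohex-2-en-1-one
Conditions: KN(SiMe3)2 (2.3 equiv), THF, −78 °C; 2-(phenylsulfonyl)-3-phenyloxaziridine, −78 °C; aq. NH4Cl
Reagents that add atoms: 2-(phenylsulfonyl)-3-phenyloxaziridine, O=S(=O)(c1ccccc1)N1OC1c1ccccc1
Why: Kinetic deprotonation at C6 (α′ of the enone, after the C8 alkoxide) and Davis oxidation of the cross-conjugated enolate should place the C6 hydroxyl anti to the neighbouring C1 substituent (trans, 6R), as in α′-hydroxylation of carvone-type enones.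

Step 9
Reactants: 14 (5R,6R)-6-hydroxy-5-[(3R)-3-hydroxy-6-methylhepta-1,5-dien-2-yl]-2-methylcyclohex-2-en-1-one; 15 angelic acid, (2Z)-2-methylbut-2-enoic acid
Product: 16 (1S,6R)-3-methyl-6-[(3S)-6-methyl-3-{[(2Z)-2-methylbut-2-enoyl]oxy}hepta-1,5-dien-2-yl]-2-oxocyclohex-3-en-1-yl (2Z)-2-methylbut-2-enoate
Conditions: 15 (4 equiv), PPh3, DIAD, toluene, 0 °C to rt
Reagents that add atoms: none
Why: Twofold Mitsunobu esterification should install both angelates with SN2 inversion, turning the trans C6 alcohol into the cis C6 ester and 8R into 8S, and because the acid acts as the nucleophile its Z alkene should not isomerise.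

Step 10
Reactants: 16 the bis-angelate enone named in step 9
Product: 17 (1S,2R,6R)-2-hydroxy-3-methyl-6-[(3S)-6-methyl-3-{[(2Z)-2-methylbut-2-enoyl]oxy}hepta-1,5-dien-2-yl]cyclohex-3-en-1-yl (2Z)-2-methylbut-2-enoate
Conditions: NaBH4, CeCl3·7H2O, MeOH, −78 °C
Reagents that add atoms: none
Why: Luche 1,2-reduction should deliver hydride to C5 from the face opposite the pseudoaxial C6 acyloxy group (axial attack) and give the C5 hydroxyl cis to O6 and to the C1 side chain, leaving the enoate esters untouched.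

Step 11
Reactants: 17 the allylic alcohol named in step 10
Product: 18 (1S,2S,3S,4R,6R)-2-hydroxy-1-methyl-4-[(3S)-6-methyl-3-{[(2Z)-2-methylbut-2-enoyl]oxy}hepta-1,5-dien-2-yl]-7-oxabicyclo[4.1.0]heptan-3-yl (2Z)-2-methylbut-2-enoate (oxirane on C3/C4, syn to the C5 hydroxyl)
Conditions: VO(acac)2 (3 mol %), t-BuOOH (decane solution, 1.2 equiv), CH2Cl2, 0 °C to rt
Reagents that add atoms: tert-butyl hydroperoxide, CC(C)(C)OO
Why: Vanadium-catalysed hydroxyl-directed epoxidation should oxidise only the allylic-alcohol alkene C3=C4 and deliver oxygen syn to the C5 hydroxyl, which fixes C3 and C4.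

Step 12
Reactants: 18 the epoxy alcohol named in step 11
Product: 19 (1S,2S,3S,4S,6R)-4-chloro-2,3-dihydroxy-3-methyl-6-[(3S)-6-methyl-3-{[(2Z)-2-methylbut-2-enoyl]oxy}hepta-1,5-dien-2-yl]cyclohexyl (2Z)-2-methylbut-2-enoate
Conditions: Ti(O-i-Pr)4 (1.5 equiv), Et2NH2Cl (3 equiv), CH2Cl2, rt
Reagents that add atoms: diethylammonium chloride, CC[NH2+]CC.[Cl-]
Why: Titanium-mediated opening of the 2,3-epoxy alcohol should put chloride on the distal secondary C3 with inversion (chelation, the inductive effect of O5 on C4 and the trans-diaxial Fürst–Plattner course all agree), leaving the C4 hydroxyl anti to chlorine.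

Step 13
Reactants: 19 the chlorohydrin named in step 12
Product: 20 (1S,2S,3S,4S,6R)-4-chloro-6-{(3S)-4-[(2S)-3,3-dimethyloxiran-2-yl]-3-{[(2Z)-2-methylbut-2-enoyl]oxy}but-1-en-2-yl}-2,3-dihydroxy-3-methylcyclohexyl (2Z)-2-methylbut-2-enoate (CNP0333703.2)
Conditions: L-fructose-derived Shi ketone (enantiomer of the usual D-fructose-derived ketone, 0.5 equiv), Oxone (2KHSO5·KHSO4·K2SO4), NaHCO3 (pH about 8), MeCN/dimethoxymethane/aq. Na2EDTA, 0 °C
Reagents that add atoms: potassium peroxymonosulfate (active salt of Oxone), [K+].[O-]S(=O)(=O)OO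
Why: Shi epoxidation should oxidise only the electron-rich trisubstituted C10=C11 alkene (the 1,1-disubstituted alkene and the enoates are poor dioxirane substrates) and set C10 as S under reagent control through the spiro transition state, while the near-neutral buffer spares the base-labile chlorohydrin.

**Compound list**

1 | penta-1,4-diene | C=CCC=C | starting material
2 | trichloroacetyl chloride | ClC(=O)C(Cl)(Cl)Cl | starting material
3 | dichloroketene (not isolated) | ClC(Cl)=C=O | intermediate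
4 | racemic 2,2-dichloro-3-(prop-2-en-1-yl)cyclobutan-1-one | C=CCC1CC(=O)C1(Cl)Cl | intermediate
5 | 3-(prop-2-en-1-yl)cyclobutan-1-one | C=CCC1CC(=O)C1 | intermediate
6 | tributyl(prop-1-yn-1-yl)stannane | CC#C[Sn](CCCC)(CCCC)CCCC | starting material
7 | (5R)-2-methyl-5-(prop-2-en-1-yl)-3-(tributylstannyl)cyclohex-2-en-1-one (not isolated) | C=CC[C@H]1CC([Sn](CCCC)(CCCC)CCCC)=C(C)C(=O)C1 | intermediate
8 | (5S)-2-methyl-5-(prop-2-en-1-yl)cyclohex-2-en-1-one | C=CC[C@H]1CC=C(C)C(=O)C1 | intermediate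
9 | 2-[(1R)-4-methyl-5-oxocyclohex-3-en-1-yl]acetaldehyde | O=CC[C@H]1CC=C(C)C(=O)C1 | intermediate
10 | 2-[(1S)-4-methyl-5-oxocyclohex-3-en-1-yl]prop-2-enal | C=C(C=O)[C@H]1CC=C(C)C(=O)C1 | intermediate
11 | (5S)-5-[(3R)-3-hydroxyhexa-1,5-dien-2-yl]-2-methylcyclohex-2-en-1-one | C=C([C@@H](CC=C)O)[C@H]1CC=C(C)C(=O)C1 | intermediate
12 | 2-methylbut-2-ene | CC=C(C)C | starting material
13 | (5S)-5-[(3R)-3-hydroxy-6-methylhepta-1,5-dien-2-yl]-2-methylcyclohex-2-en-1-one | C=C([C@@H](CC=C(C)C)O)[C@H]1CC=C(C)C(=O)C1 | intermediate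
14 | (5R,6R)-6-hydroxy-5-[(3R)-3-hydroxy-6-methylhepta-1,5-dien-2-yl]-2-methylcyclohex-2-en-1-one | C=C([C@@H](CC=C(C)C)O)[C@H]1CC=C(C)C(=O)[C@@H]1O | intermediate
15 | angelic acid, (2Z)-2-methylbut-2-enoic acid | C/C=C(/C)C(=O)O | starting material
16 | (1S,6R)-3-methyl-6-[(3S)-6-methyl-3-{[(2Z)-2-methylbut-2-enoyl]oxy}hepta-1,5-dien-2-yl]-2-oxocyclohex-3-en-1-yl (2Z)-2-methylbut-2-enoate | C=C([C@H](CC=C(C)C)OC(=O)/C(C)=C\C)[C@H]1CC=C(C)C(=O)[C@H]1OC(=O)/C(C)=C\C | intermediate
17 | (1S,2R,6R)-2-hydroxy-3-methyl-6-[(3S)-6-methyl-3-{[(2Z)-2-methylbut-2-enoyl]oxy}hepta-1,5-dien-2-yl]cyclohex-3-en-1-yl (2Z)-2-methylbut-2-enoate | C=C([C@H](CC=C(C)C)OC(=O)/C(C)=C\C)[C@H]1CC=C(C)[C@@H](O)[C@H]1OC(=O)/C(C)=C\C | intermediate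
18 | (1S,2S,3S,4R,6R)-2-hydroxy-1-methyl-4-[(3S)-6-methyl-3-{[(2Z)-2-methylbut-2-enoyl]oxy}hepta-1,5-dien-2-yl]-7-oxabicyclo[4.1.0]heptan-3-yl (2Z)-2-methylbut-2-enoate | C=C([C@H](CC=C(C)C)OC(=O)/C(C)=C\C)[C@H]1C[C@H]2O[C@@]2(C)[C@@H](O)[C@H]1OC(=O)/C(C)=C\C | intermediate
19 | (1S,2S,3S,4S,6R)-4-chloro-2,3-dihydroxy-3-methyl-6-[(3S)-6-methyl-3-{[(2Z)-2-methylbut-2-enoyl]oxy}hepta-1,5-dien-2-yl]cyclohexyl (2Z)-2-methylbut-2-enoate | C=C([C@H](CC=C(C)C)OC(=O)/C(C)=C\C)[C@H]1C[C@H](Cl)[C@@](C)(O)[C@@H](O)[C@H]1OC(=O)/C(C)=C\C | intermediate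
20 | (1S,2S,3S,4S,6R)-4-chloro-6-{(3S)-4-[(2S)-3,3-dimethyloxiran-2-yl]-3-{[(2Z)-2-methylbut-2-enoyl]oxy}but-1-en-2-yl}-2,3-dihydroxy-3-methylcyclohexyl (2Z)-2-methylbut-2-enoate | C=C([C@H](C[C@@H]1OC1(C)C)OC(=O)/C(C)=C\C)[C@H]1C[C@H](Cl)[C@@](C)(O)[C@@H](O)[C@H]1OC(=O)/C(C)=C\C | target

**Totals.** 13 steps; longest linear sequence 13 steps (from 1).

**Steps most likely to fail**

1. Step 3 (key step, proposed new method). What may go wrong: weak discrimination between the two enantiotopic C(O)–CH2 bonds (low enantioselectivity), or consumption of the alkynylstannane by nickel-mediated oligomerisation before insertion. Fallback with known chemistry, setting out from 5: the established achiral catalyst Ni(cod)2/PCy3 with 6 should give racemic 2-methyl-5-(prop-2-en-1-yl)-3-(tributylstannyl)cyclohex-2-en-1-one F1, protodestannylated in the same flask to racemic 2-methyl-5-(prop-2-en-1-yl)cyclohex-2-en-1-one F2. Luche reduction should give racemic cis-2-methyl-5-(prop-2-en-1-yl)cyclohex-2-en-1-ol F3. Lipase-catalysed kinetic resolution (Candida antarctica lipase B, vinyl acetate) is expected to acetylate the 1R,5R enantiomer to (1R,5R)-2-methyl-5-(prop-2-en-1-yl)cyclohex-2-en-1-yl acetate F5 and leave (1S,5S)-2-methyl-5-(prop-2-en-1-yl)cyclohex-2-en-1-ol F4. After separation, MnO2 oxidation of F4 comes back to the route at 8.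

2. Step 9. What may go wrong: SN2′ attack at the allylic C8 position, or elimination and incomplete inversion at the hindered α-ketol carbon C6. The fallback avoids both Mitsunobu reactions and sets out from 10. Allylboration with the enantiomeric reagent (−)-Ipc2B(allyl) should give (5S)-5-[(3S)-3-hydroxyhexa-1,5-dien-2-yl]-2-methylcyclohex-2-en-1-one F6, and cross-metathesis with 12 should give (5S)-5-[(3S)-3-hydroxy-6-methylhepta-1,5-dien-2-yl]-2-methylcyclohex-2-en-1-one F7. Esterification with 15 through its 2,4,6-trichlorobenzoyl mixed anhydride (retention) should give (3S)-6-methyl-2-[(1S)-4-methyl-5-oxocyclohex-3-en-1-yl]hepta-1,5-dien-3-yl (2Z)-2-methylbut-2-enoate F8. Soft enolisation (Me3SiOTf, Et3N) should give (3S)-6-methyl-2-{(1S)-4-methyl-3-[(trimethylsilyl)oxy]cyclohexa-2,4-dien-1-yl}hepta-1,5-dien-3-yl (2Z)-2-methylbut-2-enoate F9. N-Bromosuccinimide at −78 °C should brominate C6 anti to the C1 substituent and give (3S)-2-[(1R,6R)-6-bromo-4-methyl-5-oxocyclohex-3-en-1-yl]-6-methylhepta-1,5-dien-3-yl (2Z)-2-methylbut-2-enoate F10. SN2 displacement with caesium angelate (15, Cs2CO3, DMF) inverts C6 and comes back to the route at 16.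

3. Step 12. What may go wrong: chloride attack at the tertiary C4 instead of C3, or acyl transfer from O6 to O5 through the titanium alkoxide. The fallback makes the C–Cl bond electrophilically, where water must enter at the tertiary carbon, and defers the metathesis so that no prenyl alkene competes; it sets out from 11. Hydroxylation as in step 8 should give (5R,6R)-6-hydroxy-5-[(3R)-3-hydroxyhexa-1,5-dien-2-yl]-2-methylcyclohex-2-en-1-one F11. Twofold Mitsunobu esterification with 15 should give (1S,6R)-3-methyl-6-[(3S)-3-{[(2Z)-2-methylbut-2-enoyl]oxy}hexa-1,5-dien-2-yl]-2-oxocyclohex-3-en-1-yl (2Z)-2-methylbut-2-enoate F12. Luche reduction should give (1S,2R,6R)-2-hydroxy-3-methyl-6-[(3S)-3-{[(2Z)-2-methylbut-2-enoyl]oxy}hexa-1,5-dien-2-yl]cyclohex-3-en-1-yl (2Z)-2-methylbut-2-enoate F13. N-Chlorosuccinimide in aqueous acetone should form the chloronium ion on the face opposite the three ring substituents at the most nucleophilic (trisubstituted) alkene, and water should open it at C4, giving (1S,2S,3S,4S,6R)-4-chloro-2,3-dihydroxy-3-methyl-6-[(3S)-3-{[(2Z)-2-methylbut-2-enoyl]oxy}hexa-1,5-dien-2-yl]cyclohexyl (2Z)-2-methylbut-2-enoate F14. Cross-metathesis of F14 with 12 comes back to the route at 19.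

**Further compounds**

F1 | step 3 | racemic 2-methyl-5-(prop-2-en-1-yl)-3-(tributylstannyl)cyclohex-2-en-1-one | C=CCC1CC([Sn](CCCC)(CCCC)CCCC)=C(C)C(=O)C1
F2 | step 3 | racemic 2-methyl-5-(prop-2-en-1-yl)cyclohex-2-en-1-one | C=CCC1CC=C(C)C(=O)C1
F3 | step 3 | racemic cis-2-methyl-5-(prop-2-en-1-yl)cyclohex-2-en-1-ol | C=CC[C@H]1CC=C(C)[C@@H](O)C1.C=CC[C@@H]1CC=C(C)[C@H](O)C1
F4 | step 3 | (1S,5S)-2-methyl-5-(prop-2-en-1-yl)cyclohex-2-en-1-ol | C=CC[C@H]1CC=C(C)[C@@H](O)C1
F5 | step 3 | (1R,5R)-2-methyl-5-(prop-2-en-1-yl)cyclohex-2-en-1-yl acetate | C=CC[C@@H]1CC=C(C)[C@H](OC(C)=O)C1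
F6 | step 9 | (5S)-5-[(3S)-3-hydroxyhexa-1,5-dien-2-yl]-2-methylcyclohex-2-en-1-one | C=C([C@H](CC=C)O)[C@H]1CC=C(C)C(=O)C1
F7 | step 9 | (5S)-5-[(3S)-3-hydroxy-6-methylhepta-1,5-dien-2-yl]-2-methylcyclohex-2-en-1-one | C=C([C@H](CC=C(C)C)O)[C@H]1CC=C(C)C(=O)C1
F8 | step 9 | (3S)-6-methyl-2-[(1S)-4-methyl-5-oxocyclohex-3-en-1-yl]hepta-1,5-dien-3-yl (2Z)-2-methylbut-2-enoate | C=C([C@H](CC=C(C)C)OC(=O)/C(C)=C\C)[C@H]1CC=C(C)C(=O)C1
F9 | step 9 | (3S)-6-methyl-2-{(1S)-4-methyl-3-[(trimethylsilyl)oxy]cyclohexa-2,4-dien-1-yl}hepta-1,5-dien-3-yl (2Z)-2-methylbut-2-enoate | C=C([C@H](CC=C(C)C)OC(=O)/C(C)=C\C)[C@H]1CC=C(C)C(O[Si](C)(C)C)=C1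
F10 | step 9 | (3S)-2-[(1R,6R)-6-bromo-4-methyl-5-oxocyclohex-3-en-1-yl]-6-methylhepta-1,5-dien-3-yl (2Z)-2-methylbut-2-enoate | C=C([C@H](CC=C(C)C)OC(=O)/C(C)=C\C)[C@H]1CC=C(C)C(=O)[C@@H]1Br
F11 | step 12 | (5R,6R)-6-hydroxy-5-[(3R)-3-hydroxyhexa-1,5-dien-2-yl]-2-methylcyclohex-2-en-1-one | C=C([C@@H](CC=C)O)[C@H]1CC=C(C)C(=O)[C@@H]1O
F12 | step 12 | (1S,6R)-3-methyl-6-[(3S)-3-{[(2Z)-2-methylbut-2-enoyl]oxy}hexa-1,5-dien-2-yl]-2-oxocyclohex-3-en-1-yl (2Z)-2-methylbut-2-enoate | C=C([C@H](CC=C)OC(=O)/C(C)=C\C)[C@H]1CC=C(C)C(=O)[C@H]1OC(=O)/C(C)=C\C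
F13 | step 12 | (1S,2R,6R)-2-hydroxy-3-methyl-6-[(3S)-3-{[(2Z)-2-methylbut-2-enoyl]oxy}hexa-1,5-dien-2-yl]cyclohex-3-en-1-yl (2Z)-2-methylbut-2-enoate | C=C([C@H](CC=C)OC(=O)/C(C)=C\C)[C@H]1CC=C(C)[C@@H](O)[C@H]1OC(=O)/C(C)=C\C
F14 | step 12 | (1S,2S,3S,4S,6R)-4-chloro-2,3-dihydroxy-3-methyl-6-[(3S)-3-{[(2Z)-2-methylbut-2-enoyl]oxy}hexa-1,5-dien-2-yl]cyclohexyl (2Z)-2-methylbut-2-enoate | C=C([C@H](CC=C)OC(=O)/C(C)=C\C)[C@H]1C[C@H](Cl)[C@@](C)(O)[C@@H](O)[C@H]1OC(=O)/C(C)=C\C
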